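**Assumption:** the target SMILES has no stereodescriptor and the molecule has no stereocentre (rotation about the aryl–indenone bonds is taken as free), so it is made as the one achiral compound; every transient stereocentre is racemic and is destroyed later.

This route has not been run; the conditions are proposed by analogy with known reactions.

## Retrosynthetic overview

Rings: A = benzo ring of the indenone, B = dihydroxytolyl group on C3, C = aryl group on C2, D = benzoate ring.

1. Ascomindone B ⇐ its penta-MOM ether (acid deprotection last) ⇐ intramolecular aldol condensation of a 2-(arylacetyl)benzophenone, which closes the five-membered ring (C2=C3). This is the only ring built; all four benzene rings are bought.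
2. Key C–C bond (C1–C2): intermolecular crossed Claisen condensation of the enolate of an allyl arylacetate (rings C/D) with a methyl 2-aroylbenzoate (rings A/B), then palladium-mediated loss of the allyl ester carbon.
3. Rings C/D: diaryl ether by SNAr of a 2,6-disubstituted phenol on 2-fluoro-6-(methoxymethoxy)-4-methylbenzaldehyde. The phenol comes from 2-hydroxy-5-methoxybenzaldehyde (O-allylation, Dakin oxidation, MOM protection, Claisen rearrangement); its allyl group becomes CH2CO2allyl.
4. Rings A/B: Vilsmeier formylation and BCl3 ortho-demethylation of methyl 3,5-dimethoxybenzoate fix the OH/OMe pattern of ring A. Ortho-lithiated orcinol bis-MOM ether adds to the aldehyde to give a phthalide, which is opened and oxidised to the keto ester.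

## Route

**Step 1**
Reactants: 1 2-hydroxy-5-methoxybenzaldehyde; 2 allyl bromide
Product: 3 2-(allyloxy)-5-methoxybenzaldehyde
Conditions: K2CO3, DMF, 60 °C
Reagents that add atoms: none
Why: Williamson O-alkylation (SN2) of the acidic salicylaldehyde phenol is clean and forms no stereocentre.

**Step 2**
Reactants: 3 2-(allyloxy)-5-methoxybenzaldehyde
Product: 5 2-(allyloxy)-5-methoxyphenol, via 2-(allyloxy)-5-methoxyphenyl formate 4 (not isolated)
Conditions: 30 % H2O2, H2SO4 (cat.), MeOH, rt
Reagents that add atoms: hydrogen peroxide, OO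
Why: Dakin-type (Baeyer–Villiger) oxidation, in which the electron-rich ortho-alkoxyaryl group migrates to oxygen and the formate is methanolysed, while the isolated allyl double bond is inert to H2O2.

**Step 3**
Reactants: 5 2-(allyloxy)-5-methoxyphenol
Product: 6 1-(allyloxy)-4-methoxy-2-(methoxymethoxy)benzene
Conditions: NaH, MOMCl, THF/DMF, 0 °C → rt
Reagents that add atoms: chloromethyl methyl ether (MOMCl), COCCl
Why: O-alkylation of the sodium phenoxide gives the base-stable MOM acetal (protection) that survives all later organometallic and basic steps.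

**Step 4**
Reactants: 6 1-(allyloxy)-4-methoxy-2-(methoxymethoxy)benzene
Product: 8 2-allyl-4-methoxy-6-(methoxymethoxy)phenol, via 6-allyl-4-methoxy-2-(methoxymethoxy)cyclohexa-2,4-dien-1-one 7 (not isolated)
Conditions: N,N-diethylaniline, 190 °C, sealed tube
Reagents that add atoms: none
Why: aromatic Claisen rearrangement ([3,3]-sigmatropic) can only deliver the allyl group to the single free ortho position (the other ortho and the para positions are substituted), and tautomerisation of the dienone unveils exactly the phenol needed for the ether bond.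

**Step 5**
Reactants: 9 3-fluoro-5-methylphenol
Product: 10 1-fluoro-3-(methoxymethoxy)-5-methylbenzene
Conditions: NaH, MOMCl, DMF, 0 °C → rt
Reagents that add atoms: chloromethyl methyl ether (MOMCl), COCCl
Why: MOM protection by phenoxide alkylation also installs a strong ortho-directing group for the next step.

**Step 6**
Reactants: 10 1-fluoro-3-(methoxymethoxy)-5-methylbenzene
Product: 13 2-fluoro-6-(methoxymethoxy)-4-methylbenzaldehyde, via [2-fluoro-6-(methoxymethoxy)-4-methylphenyl]lithium 11 (not isolated), via lithium hemiaminal alkoxide 12 (not isolated)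
Conditions: n-BuLi, THF, −78 °C, 1 h; DMF, −78 → 0 °C; H2O
Reagents that add atoms: N,N-dimethylformamide, CN(C)C=O
Why: directed ortho-lithiation occurs at the position flanked by both fluorine and OMOM (the most acidic C–H), −78 °C suppresses benzyne formation, and DMF formylates the aryllithium.

**Step 7**
Reactants: 8 2-allyl-4-methoxy-6-(methoxymethoxy)phenol; 13 2-fluoro-6-(methoxymethoxy)-4-methylbenzaldehyde
Product: 14 2-[2-allyl-4-methoxy-6-(methoxymethoxy)phenoxy]-6-(methoxymethoxy)-4-methylbenzaldehyde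
Conditions: Cs2CO3, DMF, 90 °C
Reagents that add atoms: none
Why: nucleophilic aromatic substitution (SNAr) in which the electron-rich caesium phenoxide displaces the fluoride activated by the ortho formyl group through a Meisenheimer adduct.

**Step 8**
Reactants: 14 2-[2-allyl-4-methoxy-6-(methoxymethoxy)phenoxy]-6-(methoxymethoxy)-4-methylbenzaldehyde
Product: 15 2-[2-allyl-4-methoxy-6-(methoxymethoxy)phenoxy]-6-(methoxymethoxy)-4-methylbenzoic acid
Conditions: NaClO2, NaH2PO4, 2-methyl-2-butene, t-BuOH/H2O, rt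
Reagents that add atoms: sodium chlorite, [Na+].[O-]Cl=O
Why: Pinnick oxidation converts even hindered aryl aldehydes to acids at about pH 4, where MOM ethers survive, and the scavenger protects the allyl group and the electron-rich rings from hypochlorite.

**Step 9**
Reactants: 15 2-[2-allyl-4-methoxy-6-(methoxymethoxy)phenoxy]-6-(methoxymethoxy)-4-methylbenzoic acid
Product: 16 methyl 2-[2-allyl-4-methoxy-6-(methoxymethoxy)phenoxy]-6-(methoxymethoxy)-4-methylbenzoate
Conditions: MeI, K2CO3, DMF, rt
Reagents that add atoms: iodomethane, CI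
Why: SN2 methylation of the carboxylate esterifies a di-ortho-substituted acid that would resist Fischer esterification, and installs the methyl ester of the target.

**Step 10**
Reactants: 16 methyl 2-[2-allyl-4-methoxy-6-(methoxymethoxy)phenoxy]-6-(methoxymethoxy)-4-methylbenzoate
Product: 18 methyl 2-[4-methoxy-6-(methoxymethoxy)-2-(2-oxoethyl)phenoxy]-6-(methoxymethoxy)-4-methylbenzoate, via racemic 2-(2,3-dihydroxypropyl) diol 17 (not isolated)
Conditions: OsO4 (2 mol %), NaIO4, 2,6-lutidine, dioxane/H2O, rt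
Reagents that add atoms: sodium periodate, [Na+].[O-]I(=O)(=O)=O (aldehyde oxygen, relayed by catalytic OsO4)
Why: Lemieux–Johnson oxidation (dihydroxylation, then periodate glycol cleavage) removes the terminal carbon of the only alkene, and 2,6-lutidine keeps the medium non-acidic for the MOM groups.

**Step 11**
Reactants: 18 methyl 2-[4-methoxy-6-(methoxymethoxy)-2-(2-oxoethyl)phenoxy]-6-(methoxymethoxy)-4-methylbenzoate
Product: 19 2-{5-methoxy-2-[2-(methoxycarbonyl)-3-(methoxymethoxy)-5-methylphenoxy]-3-(methoxymethoxy)phenyl}acetic acid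
Conditions: NaClO2, NaH2PO4, 2-methyl-2-butene, t-BuOH/H2O, 0 °C → rt (crude 18 used at once)
Reagents that add atoms: sodium chlorite, [Na+].[O-]Cl=O
Why: Pinnick oxidation takes the sensitive arylacetaldehyde to the arylacetic acid without epimerisable or acid-labile centres being at risk.

**Step 12**
Reactants: 19 2-{5-methoxy-2-[2-(methoxycarbonyl)-3-(methoxymethoxy)-5-methylphenoxy]-3-(methoxymethoxy)phenyl}acetic acid; 2 allyl bromide
Product: 20 allyl 2-{5-methoxy-2-[2-(methoxycarbonyl)-3-(methoxymethoxy)-5-methylphenoxy]-3-(methoxymethoxy)phenyl}acetate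
Conditions: K2CO3, DMF, rt
Reagents that add atoms: none
Why: carboxylate alkylation gives an allyl ester, a temporary activating group that palladium can later remove without touching the methyl ester of ring D.

**Step 13**
Reactants: 21 methyl 3,5-dimethoxybenzoate
Product: 23 methyl 2-formyl-3,5-dimethoxybenzoate, via aryl-methylidene dimethyliminium chloride 22 (not isolated)
Conditions: POCl3, DMF, 0 → 90 °C; then H2O, 60 °C
Reagents that add atoms: N,N-dimethylformamide, CN(C)C=O (formyl carbon); water, O (formyl oxygen)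
Why: Vilsmeier–Haack formylation attacks C2, which is para to one methoxy and ortho to the other and less hindered than C4 between the two methoxy groups.

**Step 14**
Reactants: 23 methyl 2-formyl-3,5-dimethoxybenzoate
Product: 25 methyl 2-formyl-3-hydroxy-5-methoxybenzoate, via aryloxydichloroborane chelate 24 (not isolated)
Conditions: BCl3 (1.5 equiv), CH2Cl2, −78 → 0 °C; then H2O
Reagents that add atoms: none
Why: chelation-controlled Lewis-acid demethylation cleaves only the methoxy group ortho to the formyl group, which fixes unambiguously which ring A oxygen becomes the free OH.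

**Step 15**
Reactants: 25 methyl 2-formyl-3-hydroxy-5-methoxybenzoate
Product: 26 methyl 2-formyl-5-methoxy-3-(methoxymethoxy)benzoate
Conditions: NaH, MOMCl, DMF, 0 °C
Reagents that add atoms: chloromethyl methyl ether (MOMCl), COCCl
Why: MOM protection by phenoxide alkylation; the aldehyde and ester have no enolisable hydrogen and tolerate NaH at 0 °C.

**Step 16**
Reactants: 27 orcinol (5-methylbenzene-1,3-diol)
Product: 28 1,3-bis(methoxymethoxy)-5-methylbenzene
Conditions: NaH (2.5 equiv), MOMCl (2.5 equiv), DMF, 0 °C → rt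
Reagents that add atoms: chloromethyl methyl ether (MOMCl), COCCl
Why: double MOM protection by phenoxide alkylation also provides two cooperating ortho-directing groups.

**Step 17**
Reactants: 28 1,3-bis(methoxymethoxy)-5-methylbenzene; 26 methyl 2-formyl-5-methoxy-3-(methoxymethoxy)benzoate
Product: 31 racemic 3-[2,6-bis(methoxymethoxy)-4-methylphenyl]-6-methoxy-4-(methoxymethoxy)-2-benzofuran-1(3H)-one, via [2,6-bis(methoxymethoxy)-4-methylphenyl]lithium 29 (not isolated), via lithium diarylmethanolate adduct 30 (not isolated)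
Conditions: 28, n-BuLi, THF, 0 °C, 1 h; then 26, −78 °C → rt; H2O
Reagents that add atoms: none
Why: directed ortho-lithiation between the two OMOM groups, then 1,2-addition to the aldehyde (far more electrophilic than the ester) and lactonisation onto the neighbouring ester give the phthalide, whose racemic stereocentre is removed in step 18.

**Step 18**
Reactants: 31 racemic 3-[2,6-bis(methoxymethoxy)-4-methylphenyl]-6-methoxy-4-(methoxymethoxy)-2-benzofuran-1(3H)-one
Product: 33 2-[2,6-bis(methoxymethoxy)-4-methylbenzoyl]-5-methoxy-3-(methoxymethoxy)benzoic acid, via potassium 2-[aryl(hydroxy)methyl]benzoate 32 (not isolated)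
Conditions: KOH, H2O/t-BuOH, 80 °C; then KMnO4 (0.7 equiv), 0 °C → rt; then aq. KHSO4 to pH 3–4, 0 °C
Reagents that add atoms: potassium hydroxide, [K+].[OH-]
Why: lactone saponification keeps the ring open as the carboxylate, so alkaline permanganate can oxidise the benzhydrol alkoxide to the diaryl ketone, and the base-stable MOM ethers are unaffected.

**Step 19**
Reactants: 33 2-[2,6-bis(methoxymethoxy)-4-methylbenzoyl]-5-methoxy-3-(methoxymethoxy)benzoic acid
Product: 34 methyl 2-[2,6-bis(methoxymethoxy)-4-methylbenzoyl]-5-methoxy-3-(methoxymethoxy)benzoate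
Conditions: MeI, K2CO3, DMF, rt
Reagents that add atoms: iodomethane, CI
Why: SN2 alkylation of the open-chain keto-carboxylate gives the normal methyl ester, not the cyclic pseudo-ester that acid-catalysed esterification can give.

**Step 20**
Reactants: 20 allyl 2-{5-methoxy-2-[2-(methoxycarbonyl)-3-(methoxymethoxy)-5-methylphenoxy]-3-(methoxymethoxy)phenyl}acetate; 34 methyl 2-[2,6-bis(methoxymethoxy)-4-methylbenzoyl]-5-methoxy-3-(methoxymethoxy)benzoate
Product: 36 racemic allyl 3-{2-[2,6-bis(methoxymethoxy)-4-methylbenzoyl]-5-methoxy-3-(methoxymethoxy)phenyl}-2-{5-methoxy-2-[2-(methoxycarbonyl)-3-(methoxymethoxy)-5-methylphenoxy]-3-(methoxymethoxy)phenyl}-3-oxopropanoate, via lithium enolate of the allyl arylacetate 35 (not isolated)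
Conditions: 20 (1.2 equiv), LiN(SiMe3)2 (2.4 equiv), THF, −78 °C; then 34 (1.0 equiv), −78 → 0 °C; AcOH
Reagents that add atoms: none
Why: crossed Claisen condensation in which the only enolisable partner (20) acylates at the ring A ester, because the ketone of 34 is shielded by four ortho substituents and the ring D ester by two; deprotonation of the β-keto ester drives it, and the racemic stereocentre is lost in step 21.

**Step 21**
Reactants: 36 racemic allyl β-keto ester (named in step 20)
Product: 38 methyl 2-[2-(2-{2-[2,6-bis(methoxymethoxy)-4-methylbenzoyl]-5-methoxy-3-(methoxymethoxy)phenyl}-2-oxoethyl)-4-methoxy-6-(methoxymethoxy)phenoxy]-6-(methoxymethoxy)-4-methylbenzoate, via β-keto acid 37 (not isolated)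
Conditions: Pd(PPh3)4 (5 mol %), morpholine (3 equiv), THF, rt → 40 °C
Reagents that add atoms: none
Why: Tsuji-type deallylation, in which zerovalent palladium ionises the allyl ester to a π-allyl complex trapped by morpholine and the β-keto acid decarboxylates spontaneously under neutral conditions that leave both methyl esters and all MOM groups alone.

**Step 22**
Reactants: 38 diketone (named in step 21)
Product: 40 methyl 2-[2-{3-[2,6-bis(methoxymethoxy)-4-methylphenyl]-6-methoxy-4-(methoxymethoxy)-1-oxo-1H-inden-2-yl}-4-methoxy-6-(methoxymethoxy)phenoxy]-6-(methoxymethoxy)-4-methylbenzoate, via 3-hydroxyindan-1-one aldol adduct 39 (not isolated)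
Conditions: NaOMe (0.5 equiv), MeOH/THF, 50 °C
Reagents that add atoms: none
Why: intramolecular aldol condensation, in which the benzylic ketone enolate closes the five-membered ring onto the neighbouring diaryl ketone and E1cB dehydration to the conjugated 2,3-diarylindenone makes it irreversible; methoxide exchange at the methyl ester is degenerate and no stereocentre remains.

**Step 23**
Reactants: 40 penta-MOM ether of ascomindone B (named in step 22)
Product: 41 ascomindone B, methyl 2-{2-[3-(2,6-dihydroxy-4-methylphenyl)-4-hydroxy-6-methoxy-1-oxo-1H-inden-2-yl]-6-hydroxy-4-methoxyphenoxy}-6-hydroxy-4-methylbenzoate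
Conditions: HCl (3 M aq.), MeOH/THF, 45 °C
Reagents that add atoms: none
Why: acid-catalysed acetal cleavage removes all five MOM groups (methanol takes up the CH2 as dimethoxymethane), while the aryl methyl ethers, the methyl ester (degenerate exchange in MeOH) and the indenone are stable.

## Compound list

1 | 2-hydroxy-5-methoxybenzaldehyde | COc1ccc(O)c(C=O)c1 | starting material
2 | allyl bromide | C=CCBr | starting material
3 | 2-(allyloxy)-5-methoxybenzaldehyde | COc1ccc(OCC=C)c(C=O)c1 | intermediate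
4 | 2-(allyloxy)-5-methoxyphenyl formate | COc1ccc(OCC=C)c(OC=O)c1 | intermediate (not isolated)
5 | 2-(allyloxy)-5-methoxyphenol | COc1ccc(OCC=C)c(O)c1 | intermediate
6 | 1-(allyloxy)-4-methoxy-2-(methoxymethoxy)benzene | COCOc1cc(OC)ccc1OCC=C | intermediate
7 | 6-allyl-4-methoxy-2-(methoxymethoxy)cyclohexa-2,4-dien-1-one (racemic) | COCOC1=CC(OC)=CC(CC=C)C1=O | intermediate (not isolated)
8 | 2-allyl-4-methoxy-6-(methoxymethoxy)phenol | COCOc1cc(OC)cc(CC=C)c1O | intermediate
9 | 3-fluoro-5-methylphenol | Cc1cc(O)cc(F)c1 | starting material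
10 | 1-fluoro-3-(methoxymethoxy)-5-methylbenzene | COCOc1cc(C)cc(F)c1 | intermediate
11 | [2-fluoro-6-(methoxymethoxy)-4-methylphenyl]lithium | [Li]c1c(F)cc(C)cc1OCOC | intermediate (not isolated)
12 | lithium (dimethylamino)[2-fluoro-6-(methoxymethoxy)-4-methylphenyl]methanolate (racemic) | [Li+].[O-]C(N(C)C)c1c(F)cc(C)cc1OCOC | intermediate (not isolated)
13 | 2-fluoro-6-(methoxymethoxy)-4-methylbenzaldehyde | COCOc1cc(C)cc(F)c1C=O | intermediate
14 | 2-[2-allyl-4-methoxy-6-(methoxymethoxy)phenoxy]-6-(methoxymethoxy)-4-methylbenzaldehyde | COCOc1cc(C)cc(Oc2c(CC=C)cc(OC)cc2OCOC)c1C=O | intermediate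
15 | 2-[2-allyl-4-methoxy-6-(methoxymethoxy)phenoxy]-6-(methoxymethoxy)-4-methylbenzoic acid | COCOc1cc(C)cc(Oc2c(CC=C)cc(OC)cc2OCOC)c1C(=O)O | intermediate
16 | methyl 2-[2-allyl-4-methoxy-6-(methoxymethoxy)phenoxy]-6-(methoxymethoxy)-4-methylbenzoate | COCOc1cc(C)cc(Oc2c(CC=C)cc(OC)cc2OCOC)c1C(=O)OC | intermediate
17 | methyl 2-[2-(2,3-dihydroxypropyl)-4-methoxy-6-(methoxymethoxy)phenoxy]-6-(methoxymethoxy)-4-methylbenzoate (racemic) | COCOc1cc(C)cc(Oc2c(CC(O)CO)cc(OC)cc2OCOC)c1C(=O)OC | intermediate (not isolated)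
18 | methyl 2-[4-methoxy-6-(methoxymethoxy)-2-(2-oxoethyl)phenoxy]-6-(methoxymethoxy)-4-methylbenzoate | COCOc1cc(C)cc(Oc2c(CC=O)cc(OC)cc2OCOC)c1C(=O)OC | intermediate
19 | 2-{5-methoxy-2-[2-(methoxycarbonyl)-3-(methoxymethoxy)-5-methylphenoxy]-3-(methoxymethoxy)phenyl}acetic acid | COCOc1cc(C)cc(Oc2c(CC(=O)O)cc(OC)cc2OCOC)c1C(=O)OC | intermediate
20 | allyl 2-{5-methoxy-2-[2-(methoxycarbonyl)-3-(methoxymethoxy)-5-methylphenoxy]-3-(methoxymethoxy)phenyl}acetate | COCOc1cc(C)cc(Oc2c(CC(=O)OCC=C)cc(OC)cc2OCOC)c1C(=O)OC | intermediate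
21 | methyl 3,5-dimethoxybenzoate | COC(=O)c1cc(OC)cc(OC)c1 | starting material
22 | [2,4-dimethoxy-6-(methoxycarbonyl)phenyl]methylidene-dimethyliminium chloride | COC(=O)c1cc(OC)cc(OC)c1C=[N+](C)C.[Cl-] | intermediate (not isolated)
23 | methyl 2-formyl-3,5-dimethoxybenzoate | COC(=O)c1cc(OC)cc(OC)c1C=O | intermediate
24 | methyl 3-[(dichloroboranyl)oxy]-2-formyl-5-methoxybenzoate | COC(=O)c1cc(OC)cc(OB(Cl)Cl)c1C=O | intermediate (not isolated)
25 | methyl 2-formyl-3-hydroxy-5-methoxybenzoate | COC(=O)c1cc(OC)cc(O)c1C=O | intermediate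
26 | methyl 2-formyl-5-methoxy-3-(methoxymethoxy)benzoate | COC(=O)c1cc(OC)cc(OCOC)c1C=O | intermediate
27 | orcinol (5-methylbenzene-1,3-diol) | Cc1cc(O)cc(O)c1 | starting material
28 | 1,3-bis(methoxymethoxy)-5-methylbenzene | COCOc1cc(C)cc(OCOC)c1 | intermediate
29 | [2,6-bis(methoxymethoxy)-4-methylphenyl]lithium | [Li]c1c(OCOC)cc(C)cc1OCOC | intermediate (not isolated)
30 | lithium [2,6-bis(methoxymethoxy)-4-methylphenyl][4-methoxy-2-(methoxycarbonyl)-6-(methoxymethoxy)phenyl]methanolate (racemic) | [Li+].[O-]C(c1c(OCOC)cc(C)cc1OCOC)c1c(OCOC)cc(OC)cc1C(=O)OC | intermediate (not isolated)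
31 | 3-[2,6-bis(methoxymethoxy)-4-methylphenyl]-6-methoxy-4-(methoxymethoxy)-2-benzofuran-1(3H)-one (racemic) | O=C1OC(c2c(OCOC)cc(C)cc2OCOC)c2c(OCOC)cc(OC)cc12 | intermediate
32 | potassium 2-{[2,6-bis(methoxymethoxy)-4-methylphenyl](hydroxy)methyl}-5-methoxy-3-(methoxymethoxy)benzoate (racemic) | [K+].[O-]C(=O)c1cc(OC)cc(OCOC)c1C(O)c1c(OCOC)cc(C)cc1OCOC | intermediate (not isolated)
33 | 2-[2,6-bis(methoxymethoxy)-4-methylbenzoyl]-5-methoxy-3-(methoxymethoxy)benzoic acid | OC(=O)c1cc(OC)cc(OCOC)c1C(=O)c1c(OCOC)cc(C)cc1OCOC | intermediate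
34 | methyl 2-[2,6-bis(methoxymethoxy)-4-methylbenzoyl]-5-methoxy-3-(methoxymethoxy)benzoate | COC(=O)c1cc(OC)cc(OCOC)c1C(=O)c1c(OCOC)cc(C)cc1OCOC | intermediate
35 | lithium enolate of 20 | [Li+].[O-]C(OCC=C)=Cc1cc(OC)cc(OCOC)c1Oc1cc(C)cc(OCOC)c1C(=O)OC | intermediate (not isolated)
36 | allyl 3-{2-[2,6-bis(methoxymethoxy)-4-methylbenzoyl]-5-methoxy-3-(methoxymethoxy)phenyl}-2-{5-methoxy-2-[2-(methoxycarbonyl)-3-(methoxymethoxy)-5-methylphenoxy]-3-(methoxymethoxy)phenyl}-3-oxopropanoate (racemic) | COC(=O)c1c(OCOC)cc(C)cc1Oc1c(OCOC)cc(OC)cc1C(C(=O)OCC=C)C(=O)c1cc(OC)cc(OCOC)c1C(=O)c1c(OCOC)cc(C)cc1OCOC | intermediate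
37 | 3-{2-[2,6-bis(methoxymethoxy)-4-methylbenzoyl]-5-methoxy-3-(methoxymethoxy)phenyl}-2-{5-methoxy-2-[2-(methoxycarbonyl)-3-(methoxymethoxy)-5-methylphenoxy]-3-(methoxymethoxy)phenyl}-3-oxopropanoic acid (racemic) | COC(=O)c1c(OCOC)cc(C)cc1Oc1c(OCOC)cc(OC)cc1C(C(=O)O)C(=O)c1cc(OC)cc(OCOC)c1C(=O)c1c(OCOC)cc(C)cc1OCOC | intermediate (not isolated)
38 | methyl 2-[2-(2-{2-[2,6-bis(methoxymethoxy)-4-methylbenzoyl]-5-methoxy-3-(methoxymethoxy)phenyl}-2-oxoethyl)-4-methoxy-6-(methoxymethoxy)phenoxy]-6-(methoxymethoxy)-4-methylbenzoate | COC(=O)c1c(OCOC)cc(C)cc1Oc1c(OCOC)cc(OC)cc1CC(=O)c1cc(OC)cc(OCOC)c1C(=O)c1c(OCOC)cc(C)cc1OCOC | intermediate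
39 | methyl 2-[2-{3-[2,6-bis(methoxymethoxy)-4-methylphenyl]-3-hydroxy-6-methoxy-4-(methoxymethoxy)-1-oxo-2,3-dihydro-1H-inden-2-yl}-4-methoxy-6-(methoxymethoxy)phenoxy]-6-(methoxymethoxy)-4-methylbenzoate (diastereomer mixture) | COC(=O)c1c(OCOC)cc(C)cc1Oc1c(OCOC)cc(OC)cc1C1C(=O)c2cc(OC)cc(OCOC)c2C1(O)c1c(OCOC)cc(C)cc1OCOC | intermediate (not isolated)
40 | methyl 2-[2-{3-[2,6-bis(methoxymethoxy)-4-methylphenyl]-6-methoxy-4-(methoxymethoxy)-1-oxo-1H-inden-2-yl}-4-methoxy-6-(methoxymethoxy)phenoxy]-6-(methoxymethoxy)-4-methylbenzoate | COC(=O)c1c(OCOC)cc(C)cc1Oc1c(OCOC)cc(OC)cc1C1=C(c2c(OCOC)cc(C)cc2OCOC)c2c(OCOC)cc(OC)cc2C1=O | intermediate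
41 | ascomindone B | COC(=O)c1c(O)cc(C)cc1Oc1c(O)cc(OC)cc1C1=C(c2c(O)cc(C)cc2O)c2c(O)cc(OC)cc2C1=O | target

## Step count and risks

Total step count: 23.
Longest linear sequence: 14 steps (steps 1–4, 7–12, 20–23, from compound 1).

The three steps most likely to fail:

**Step 20 (crossed Claisen).** The acylation of a hindered α-aryl ester enolate by a methyl benzoate may be slow, and on warming the enolate 35 could instead attack its own ring D ester (seven-membered Dieckmann closure). The fallback replaces the ester electrophile by an aldehyde and sets out from 31 and 20, coming back at 36. Phthalide 31 is reduced with LiAlH4 (THF, 0 °C) to [2,6-bis(methoxymethoxy)-4-methylphenyl][2-(hydroxymethyl)-4-methoxy-6-(methoxymethoxy)phenyl]methanol F7. Swern oxidation (oxalyl chloride, DMSO, Et3N, −78 °C; both hydroxyls are activated before base is added, which avoids lactol and lactone formation) gives 2-[2,6-bis(methoxymethoxy)-4-methylbenzoyl]-5-methoxy-3-(methoxymethoxy)benzaldehyde F8. Aldol addition of the lithium enolate 35 to the aldehyde of F8 at −78 °C, which is fast and leaves both esters and the shielded ketone alone, gives allyl 3-{2-[2,6-bis(methoxymethoxy)-4-methylbenzoyl]-5-methoxy-3-(methoxymethoxy)phenyl}-3-hydroxy-2-{5-methoxy-2-[2-(methoxycarbonyl)-3-(methoxymethoxy)-5-methylphenoxy]-3-(methoxymethoxy)phenyl}propanoate F9 as a diastereomer mixture. Dess–Martin periodinane oxidation of F9 gives 36.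

**Step 7 (SNAr).** The phenoxide of 8 is flanked by two ortho groups and the fluoride of 13 is activated by one formyl group only. The fallback sets out from 8 and comes back at 14. Phenol 8 and commercial 2,6-difluoro-4-methylbenzaldehyde (Cc1cc(F)c(C=O)c(F)c1), whose second fluorine accelerates the first substitution, react with K2CO3 in DMF at 60 °C to give 2-[2-allyl-4-methoxy-6-(methoxymethoxy)phenoxy]-6-fluoro-4-methylbenzaldehyde F1. The remaining fluoride is displaced by the sodium alkoxide of 2-(methylsulfonyl)ethanol (NaH, DMF, 0 °C → rt) to give 2-[2-allyl-4-methoxy-6-(methoxymethoxy)phenoxy]-4-methyl-6-[2-(methylsulfonyl)ethoxy]benzaldehyde F2. In the same flask F2 loses methyl vinyl sulfone by E1cB elimination to give 2-[2-allyl-4-methoxy-6-(methoxymethoxy)phenoxy]-6-hydroxy-4-methylbenzaldehyde F3. NaH/MOMCl then gives 14.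

**Step 18 (saponification and permanganate oxidation).** The congested lactone may open slowly and permanganate may attack the electron-rich rings or the aryl methyl group. The fallback oxidises the C–H bond of the lactone directly; it sets out from 31 and comes back at 34. Deprotonation of 31 with KN(SiMe3)2 (THF, −78 °C) gives potassium 1-[2,6-bis(methoxymethoxy)-4-methylphenyl]-5-methoxy-7-(methoxymethoxy)-3-oxo-1,3-dihydro-2-benzofuran-1-ide F4. Dry O2 converts it to 3-[2,6-bis(methoxymethoxy)-4-methylphenyl]-3-hydroperoxy-6-methoxy-4-(methoxymethoxy)-2-benzofuran-1(3H)-one F5. P(OEt)3 reduces this to 3-[2,6-bis(methoxymethoxy)-4-methylphenyl]-3-hydroxy-6-methoxy-4-(methoxymethoxy)-2-benzofuran-1(3H)-one F6, the ring tautomer of 33. Under the conditions of step 19 (MeI, K2CO3, DMF) F6 opens to the keto-carboxylate and is methylated to 34.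

## Further compounds

F1 | step 7 | 2-[2-allyl-4-methoxy-6-(methoxymethoxy)phenoxy]-6-fluoro-4-methylbenzaldehyde | Cc1cc(F)c(C=O)c(Oc2c(CC=C)cc(OC)cc2OCOC)c1
F2 | step 7 | 2-[2-allyl-4-methoxy-6-(methoxymethoxy)phenoxy]-4-methyl-6-[2-(methylsulfonyl)ethoxy]benzaldehyde | Cc1cc(OCCS(C)(=O)=O)c(C=O)c(Oc2c(CC=C)cc(OC)cc2OCOC)c1
F3 | step 7 | 2-[2-allyl-4-methoxy-6-(methoxymethoxy)phenoxy]-6-hydroxy-4-methylbenzaldehyde | Cc1cc(O)c(C=O)c(Oc2c(CC=C)cc(OC)cc2OCOC)c1
F4 | step 18 | potassium 1-[2,6-bis(methoxymethoxy)-4-methylphenyl]-5-methoxy-7-(methoxymethoxy)-3-oxo-1,3-dihydro-2-benzofuran-1-ide | [K+].O=C1O[C-](c2c(OCOC)cc(C)cc2OCOC)c2c(OCOC)cc(OC)cc12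
F5 | step 18 | 3-[2,6-bis(methoxymethoxy)-4-methylphenyl]-3-hydroperoxy-6-methoxy-4-(methoxymethoxy)-2-benzofuran-1(3H)-one (racemic) | O=C1OC(OO)(c2c(OCOC)cc(C)cc2OCOC)c2c(OCOC)cc(OC)cc12
F6 | step 18 | 3-[2,6-bis(methoxymethoxy)-4-methylphenyl]-3-hydroxy-6-methoxy-4-(methoxymethoxy)-2-benzofuran-1(3H)-one (racemic) | O=C1OC(O)(c2c(OCOC)cc(C)cc2OCOC)c2c(OCOC)cc(OC)cc12
F7 | step 20 | [2,6-bis(methoxymethoxy)-4-methylphenyl][2-(hydroxymethyl)-4-methoxy-6-(methoxymethoxy)phenyl]methanol (racemic) | OCc1cc(OC)cc(OCOC)c1C(O)c1c(OCOC)cc(C)cc1OCOC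
F8 | step 20 | 2-[2,6-bis(methoxymethoxy)-4-methylbenzoyl]-5-methoxy-3-(methoxymethoxy)benzaldehyde | O=Cc1cc(OC)cc(OCOC)c1C(=O)c1c(OCOC)cc(C)cc1OCOC
F9 | step 20 | allyl 3-{2-[2,6-bis(methoxymethoxy)-4-methylbenzoyl]-5-methoxy-3-(methoxymethoxy)phenyl}-3-hydroxy-2-{5-methoxy-2-[2-(methoxycarbonyl)-3-(methoxymethoxy)-5-methylphenoxy]-3-(methoxymethoxy)phenyl}propanoate (diastereomer mixture) | COC(=O)c1c(OCOC)cc(C)cc1Oc1c(OCOC)cc(OC)cc1C(C(=O)OCC=C)C(O)c1cc(OC)cc(OCOC)c1C(=O)c1c(OCOC)cc(C)cc1OCOC
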